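**Retrosynthetic overview**
1. Target 30 ⇒ dimer 23 (ring B–CH2–central ring, central ring already butyrylated, one free CH) + ring A Mannich base 29; the last aryl–CH2 bond comes from an ortho-quinone methide alkylation.
2. 23 ⇒ 21 by Friedel–Crafts butyrylation of the central ring and hydrogenolysis of four benzyl ethers.
3. 21 ⇒ diene 10 + ynone 19. The strategy rests on ring B, the hexasubstituted benzene with C1 bridge CH2, C2 OH, C3 butyryl, C4 OH, C5 CH3, C6 OCH3: its C4–C5–C6–C1 unit is a 1,1,3-trioxygenated diene that already carries the bridge carbon and the central ring, and its C2–C3 unit is 1-(benzyloxy)hex-1-yn-3-one; Diels–Alder reaction and aromatisation form C1–C2 and C3–C4.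
4. 10 ⇒ dianion of methyl 2-methyl-3-oxobutanoate + 2,4,6-tris(benzyloxy)benzaldehyde (aldol, ionic deoxygenation, O-methylation, silylation); 19 ⇒ benzyl alcohol, trichloroethylene, butanal.
5. Ring order: the central ring and ring A are bought as phloroglucinols; ring B is the only ring formed (step 9).

Key step: step 9

Assumption (remark on the chemistry): the target has no stereocentre. The stereocentres of 6, 18 and 20 are left uncontrolled because each is destroyed later, and the geometry of the ketene acetal bond of 10 is left undefined because it does not reach the product.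

**Route**

Step 1
Reactants: 1 1,3,5-tris(benzyloxy)benzene
Product: 3 2,4,6-tris(benzyloxy)benzaldehyde, via iminium chloride 2 (not isolated)
Conditions: POCl3 (1.2 equiv), DMF, 0 °C → rt; then H2O, 0 °C → rt
Reagents that add atoms: N,N-dimethylformamide CN(C)C=O; water O
Why: Vilsmeier–Haack formylation, in which the symmetrical, strongly activated trialkoxybenzene is attacked once by the chloroiminium ion and the iminium salt is hydrolysed to an aldehyde that deactivates the ring against a second formylation.

Step 2
Reactants: 3 2,4,6-tris(benzyloxy)benzaldehyde; 4 methyl 2-methyl-3-oxobutanoate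
Product: 6 methyl 5-hydroxy-2-methyl-3-oxo-5-[2,4,6-tris(benzyloxy)phenyl]pentanoate (mixture of racemic diastereomers), via acetoacetate dianion 5 (not isolated)
Conditions: 4, NaH (1.1 equiv), THF, 0 °C; n-BuLi (1.05 equiv), 0 °C; then 3, −78 °C; AcOH (2 equiv), −78 °C
Reagents that add atoms: none
Why: Aldol addition of the acetoacetate dianion, which reacts at its more basic terminal (γ) carbon with an aldehyde that has no α-hydrogen; the two new stereocentres need no control because both are removed (C5 in step 3, C2 in step 4).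

Step 3
Reactants: 6 methyl 5-hydroxy-2-methyl-3-oxo-5-[2,4,6-tris(benzyloxy)phenyl]pentanoate
Product: 7 methyl 2-methyl-3-oxo-5-[2,4,6-tris(benzyloxy)phenyl]pentanoate (racemic)
Conditions: Et3SiH (3 equiv), TFA (5 equiv), CH2Cl2, −20 → 0 °C
Reagents that add atoms: none
Why: Ionic hydrogenation (Kursanov–Parnes type), in which the benzylic alcohol ionises to a cation stabilised by three alkoxy groups and is trapped by hydride from the silane; this avoids the unstable 2,4,6-trialkoxybenzyl halide that a direct dianion alkylation would need.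

Step 4
Reactants: 7 methyl 2-methyl-3-oxo-5-[2,4,6-tris(benzyloxy)phenyl]pentanoate
Product: 8 methyl (2E)-3-methoxy-2-methyl-5-[2,4,6-tris(benzyloxy)phenyl]pent-2-enoate
Conditions: HC(OMe)3 (3 equiv), H2SO4 (cat.), MeOH, rt → 50 °C; concentrate
Reagents that add atoms: trimethyl orthoformate COC(OC)OC
Why: Acid-catalysed ketalisation of the ketone by the orthoformate and loss of methanol give the conjugated β-methoxy enoate (enol ether formation from a β-keto ester); any (2Z) or β,γ-unsaturated isomer converges on the same dienolate in step 5.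

Step 5
Reactants: 8 methyl (2E)-3-methoxy-2-methyl-5-[2,4,6-tris(benzyloxy)phenyl]pent-2-enoate
Product: 10 (3Z)-1,3-dimethoxy-2-methyl-1-(trimethylsilyloxy)-5-[2,4,6-tris(benzyloxy)phenyl]penta-1,3-diene, via lithium dienolate 9 (not isolated)
Conditions: LiN(iPr)2 (1.15 equiv), THF, −78 °C; Me3SiCl (1.3 equiv), −78 → 0 °C; pentane, filtration under argon, used crude
Reagents that add atoms: chlorotrimethylsilane C[Si](C)(C)Cl
Why: γ-Deprotonation of the β-methoxy enoate and O-silylation of the dienolate is the standard preparation of 1,3-dialkoxy-1-silyloxy dienes (Brassard-type dienes), and allylic 1,3-strain with the C2 methyl group should place the arylmethyl group cis to the C3 methoxy group, on the outer side of the diene.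

Step 6
Reactants: 11 benzyl alcohol; 12 trichloroethylene
Product: 14 benzyl (E)-1,2-dichlorovinyl ether, via potassium benzyloxide 13 (not isolated)
Conditions: KH (1.1 equiv), THF, 0 °C; then 12 (1.05 equiv), −40 °C → rt
Reagents that add atoms: none
Why: Alkoxide substitution on trichloroethylene by elimination–addition is the standard entry to 1,2-dichlorovinyl ethers as alkynyl ether precursors, and the trans addition gives the (E) isomer.

Step 7
Reactants: 14 benzyl (E)-1,2-dichlorovinyl ether; 15 butanal
Product: 18 1-(benzyloxy)hex-1-yn-3-ol (racemic), via benzyl chloroethynyl ether 16 (not isolated), via lithium benzyloxyacetylide 17 (not isolated)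
Conditions: n-BuLi (2.2 equiv), THF, −78 → −40 °C; then 15, −78 °C; H2O quench at −78 °C; chromatography on Et3N-deactivated silica
Reagents that add atoms: none
Why: Elimination of HCl and chlorine–lithium exchange give the lithium alkoxyacetylide, which adds to the aldehyde (acetylide 1,2-addition); the carbinol centre is racemic and is oxidised in step 8.

Step 8
Reactants: 18 1-(benzyloxy)hex-1-yn-3-ol
Product: 19 1-(benzyloxy)hex-1-yn-3-one
Conditions: activated MnO2 (15 equiv), CH2Cl2, 0 °C → rt; filtration, concentration below 20 °C, used at once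
Reagents that add atoms: none
Why: MnO2 oxidation of a propargylic alcohol runs under neutral, non-aqueous conditions, which spares the acid- and water-sensitive ynol ether.

Step 9
Reactants: 10 (3Z)-1,3-dimethoxy-2-methyl-1-(trimethylsilyloxy)-5-[2,4,6-tris(benzyloxy)phenyl]penta-1,3-diene (1.5 equiv); 19 1-(benzyloxy)hex-1-yn-3-one
Product: 21 1-[2-(benzyloxy)-6-hydroxy-4-methoxy-5-methyl-3-{[2,4,6-tris(benzyloxy)phenyl]methyl}phenyl]butan-1-one, via cyclohexadiene adduct 20 (not isolated)
Conditions: ZnCl2 (0.2 equiv, in Et2O), CH2Cl2, −40 → 0 °C; then 1 M aq. HCl, THF, 0 °C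
Reagents that add atoms: none
Why: Proposed new method: the C4 terminus of the vinylketene acetal (the carbon that carries the arylmethyl group) is its most nucleophilic site and the ZnCl2-bound ynone is most electrophilic at its β carbon (the one bearing OBn), so the first bond forms as C1–C2 of ring B, concertedly or as a vinylogous Mukaiyama–Michael addition. The zinc allenolate then closes on the silyloxycarbenium carbon (C3–C4 bond; 6-(enolexo)-exo-trig, or the second bond of a concerted [4+2]) to give cyclohexa-1,4-diene 20, and the acid work-up removes the silyl group and methanol so that C4 keeps its oxygen as the free, ketone-chelated phenol. The closest known reaction type is the Diels–Alder reaction and aromatisation of 1,3-dialkoxy-1-silyloxybutadienes with acetylenic ketones and esters, which gives salicylate-type phenols with the same orientation; what is new is the donor (benzyloxy) substituent on the β carbon of the alkyne. No stereocentre survives, since the two sp3 ring carbons of 20 (mixture of diastereomers) both become aromatic. The selectivity needed is regiochemical, and it is secured by the matched polarity of the partners (ketene acetal carbon to the α carbon, arylmethyl-bearing carbon to the β carbon) and by the (3Z) geometry of 10, which keeps the arylmethyl group outside the s-cis diene; working at or below 0 °C avoids the sigmatropic benzyl shift of the benzyl ynol ether.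

Step 10
Reactants: 21 1-[2-(benzyloxy)-6-hydroxy-4-methoxy-5-methyl-3-{[2,4,6-tris(benzyloxy)phenyl]methyl}phenyl]butan-1-one
Product: 22 1-[2,4,6-tris(benzyloxy)-3-{[2-(benzyloxy)-3-butanoyl-4-hydroxy-6-methoxy-5-methylphenyl]methyl}phenyl]butan-1-one
Conditions: butanoic acid (1.5 equiv), (CF3CO)2O (2 equiv), CH2Cl2, 0 °C → rt; then K2CO3, MeOH, rt
Reagents that add atoms: butanoic acid CCCC(=O)O
Why: Friedel–Crafts acylation with the mixed trifluoroacetic anhydride, in which the two equivalent free positions of the central tri(benzyloxy) ring are the only activated aromatic CH carbons and the first acyl group deactivates the ring against a second; the methanolysis frees the ring B phenol again should it have been acylated.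

Step 11
Reactants: 22 1-[2,4,6-tris(benzyloxy)-3-{[2-(benzyloxy)-3-butanoyl-4-hydroxy-6-methoxy-5-methylphenyl]methyl}phenyl]butan-1-one
Product: 23 1-[3-[(3-butanoyl-2,4-dihydroxy-6-methoxy-5-methylphenyl)methyl]-2,4,6-trihydroxyphenyl]butan-1-one
Conditions: H2 (1 atm), 10% Pd/C, EtOAc–MeOH, rt
Reagents that add atoms: none
Why: Hydrogenolysis of the four aryl benzyl ethers over Pd/C; the hindered, hydrogen-bonded aryl ketones and the diarylmethane should not be reduced under these mild conditions.

Step 12
Reactants: 24 2-methylbenzene-1,3,5-triol (2-methylphloroglucinol)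
Product: 25 1-(2,4,6-trihydroxy-3-methylphenyl)butan-1-one
Conditions: butanoyl chloride (1.1 equiv), AlCl3 (3.5 equiv), PhNO2–CH2Cl2, 0 °C → rt; aq. HCl
Reagents that add atoms: butanoyl chloride CCCC(=O)Cl
Why: Friedel–Crafts C-acylation of the phloroglucinol nucleus, in which the two free positions of 24 are equivalent and the acyl group stops further acylation.

Step 13
Reactants: 25 1-(2,4,6-trihydroxy-3-methylphenyl)butan-1-one
Product: 26 1-[4,6-bis(benzyloxy)-2-hydroxy-3-methylphenyl]butan-1-one
Conditions: BnBr (2.05 equiv), K2CO3 (2.2 equiv), DMF, rt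
Reagents that add atoms: benzyl bromide BrCc1ccccc1
Why: Williamson ether formation, in which the 4-OH (para to the ketone, most acidic) and the less hindered ortho 6-OH react while the 2-OH, hydrogen-bonded to the ketone and flanked by the methyl group, should remain free.

Step 14
Reactants: 26 1-[4,6-bis(benzyloxy)-2-hydroxy-3-methylphenyl]butan-1-one
Product: 27 1-[4,6-bis(benzyloxy)-2-methoxy-3-methylphenyl]butan-1-one
Conditions: MeI (3 equiv), K2CO3 (2 equiv), DMF, 50 °C
Reagents that add atoms: iodomethane CI
Why: Williamson O-methylation of the one remaining, chelated phenol, all other hydroxyl groups being blocked as benzyl ethers.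

Step 15
Reactants: 27 1-[4,6-bis(benzyloxy)-2-methoxy-3-methylphenyl]butan-1-one
Product: 28 1-(4,6-dihydroxy-2-methoxy-3-methylphenyl)butan-1-one (ring A monomer)
Conditions: H2 (1 atm), 10% Pd/C, EtOAc–MeOH, rt
Reagents that add atoms: none
Why: Hydrogenolysis of the two benzyl ethers over Pd/C, to which the methyl ether is inert.

Step 16
Reactants: 28 1-(4,6-dihydroxy-2-methoxy-3-methylphenyl)butan-1-one
Product: 29 1-{3-[(dimethylamino)methyl]-2,4-dihydroxy-6-methoxy-5-methylphenyl}butan-1-one
Conditions: 37% aq. CH2O (1.1 equiv), 40% aq. Me2NH (1.1 equiv), EtOH, 0 °C → rt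
Reagents that add atoms: formaldehyde C=O; dimethylamine CNC
Why: Mannich reaction (phenolic aminomethylation) at the only free ring carbon, which lies between two hydroxyl groups.

Step 17
Reactants: 23 1-[3-[(3-butanoyl-2,4-dihydroxy-6-methoxy-5-methylphenyl)methyl]-2,4,6-trihydroxyphenyl]butan-1-one; 29 1-{3-[(dimethylamino)methyl]-2,4-dihydroxy-6-methoxy-5-methylphenyl}butan-1-one (1.1 equiv)
Product: 30 1-[3-[(3-butanoyl-2,4-dihydroxy-6-methoxy-5-methylphenyl)methyl]-5-[(3-butanoyl-2,6-dihydroxy-4-methoxy-5-methylphenyl)methyl]-2,4,6-trihydroxyphenyl]butan-1-one (CNP0171986.0)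
Conditions: 1,4-dioxane, 90 °C, argon
Reagents that add atoms: none
Why: Thermal loss of dimethylamine from the Mannich base gives an ortho-quinone methide, which C-alkylates the single free, doubly OH-activated carbon of the central ring of 23 (Mannich-base methylene bridging of acylphloroglucinols).

**Compound list**
1 | 1,3,5-tris(benzyloxy)benzene | c1ccc(COc2cc(OCc3ccccc3)cc(OCc3ccccc3)c2)cc1 | starting material
2 | N,N-dimethyl[2,4,6-tris(benzyloxy)phenyl]methaniminium chloride | C[N+](C)=Cc1c(OCc2ccccc2)cc(OCc2ccccc2)cc1OCc1ccccc1.[Cl-] | intermediate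
3 | 2,4,6-tris(benzyloxy)benzaldehyde | O=Cc1c(OCc2ccccc2)cc(OCc2ccccc2)cc1OCc1ccccc1 | intermediate
4 | methyl 2-methyl-3-oxobutanoate | COC(=O)C(C)C(C)=O | starting material
5 | sodium lithium dianion of methyl 2-methyl-3-oxobutanoate | [Na+].[Li+].C=C([O-])C(C)=C([O-])OC | intermediate
6 | methyl 5-hydroxy-2-methyl-3-oxo-5-[2,4,6-tris(benzyloxy)phenyl]pentanoate (diastereomer mixture, racemic) | COC(=O)C(C)C(=O)CC(O)c1c(OCc2ccccc2)cc(OCc2ccccc2)cc1OCc1ccccc1 | intermediate
7 | methyl 2-methyl-3-oxo-5-[2,4,6-tris(benzyloxy)phenyl]pentanoate (racemic) | COC(=O)C(C)C(=O)CCc1c(OCc2ccccc2)cc(OCc2ccccc2)cc1OCc1ccccc1 | intermediate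
8 | methyl (2E)-3-methoxy-2-methyl-5-[2,4,6-tris(benzyloxy)phenyl]pent-2-enoate | COC(=O)/C(C)=C(/OC)CCc1c(OCc2ccccc2)cc(OCc2ccccc2)cc1OCc1ccccc1 | intermediate
9 | lithium dienolate of 8 (γ-deprotonated) | [Li+].COC([O-])=C(C)/C(OC)=C/Cc1c(OCc2ccccc2)cc(OCc2ccccc2)cc1OCc1ccccc1 | intermediate
10 | (3Z)-1,3-dimethoxy-2-methyl-1-(trimethylsilyloxy)-5-[2,4,6-tris(benzyloxy)phenyl]penta-1,3-diene (ketene acetal geometry undefined) | COC(O[Si](C)(C)C)=C(C)/C(OC)=C/Cc1c(OCc2ccccc2)cc(OCc2ccccc2)cc1OCc1ccccc1 | intermediate
11 | benzyl alcohol | OCc1ccccc1 | starting material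
12 | trichloroethylene | ClC=C(Cl)Cl | starting material
13 | potassium benzyloxide | [K+].[O-]Cc1ccccc1 | intermediate
14 | benzyl (E)-1,2-dichlorovinyl ether | Cl/C=C(/Cl)OCc1ccccc1 | intermediate
15 | butanal | CCCC=O | starting material
16 | benzyl chloroethynyl ether | ClC#COCc1ccccc1 | intermediate
17 | lithium benzyloxyacetylide | [Li+].[C-]#COCc1ccccc1 | intermediate
18 | 1-(benzyloxy)hex-1-yn-3-ol (racemic) | CCCC(O)C#COCc1ccccc1 | intermediate
19 | 1-(benzyloxy)hex-1-yn-3-one | CCCC(=O)C#COCc1ccccc1 | intermediate
20 | 1-[2-(benzyloxy)-4,6-dimethoxy-5-methyl-6-(trimethylsilyloxy)-3-{[2,4,6-tris(benzyloxy)phenyl]methyl}cyclohexa-1,4-dien-1-yl]butan-1-one (diastereomer mixture) | CCCC(=O)C1=C(OCc2ccccc2)C(Cc2c(OCc3ccccc3)cc(OCc3ccccc3)cc2OCc2ccccc2)C(OC)=C(C)C1(OC)O[Si](C)(C)C | intermediate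
21 | 1-[2-(benzyloxy)-6-hydroxy-4-methoxy-5-methyl-3-{[2,4,6-tris(benzyloxy)phenyl]methyl}phenyl]butan-1-one | CCCC(=O)c1c(O)c(C)c(OC)c(Cc2c(OCc3ccccc3)cc(OCc3ccccc3)cc2OCc2ccccc2)c1OCc1ccccc1 | intermediate
22 | 1-[2,4,6-tris(benzyloxy)-3-{[2-(benzyloxy)-3-butanoyl-4-hydroxy-6-methoxy-5-methylphenyl]methyl}phenyl]butan-1-one | CCCC(=O)c1c(O)c(C)c(OC)c(Cc2c(OCc3ccccc3)c(C(=O)CCC)c(OCc3ccccc3)cc2OCc2ccccc2)c1OCc1ccccc1 | intermediate
23 | 1-[3-[(3-butanoyl-2,4-dihydroxy-6-methoxy-5-methylphenyl)methyl]-2,4,6-trihydroxyphenyl]butan-1-one | CCCC(=O)c1c(O)c(Cc2c(O)c(C(=O)CCC)c(O)c(C)c2OC)c(O)cc1O | intermediate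
24 | 2-methylbenzene-1,3,5-triol | Cc1c(O)cc(O)cc1O | starting material
25 | 1-(2,4,6-trihydroxy-3-methylphenyl)butan-1-one | CCCC(=O)c1c(O)cc(O)c(C)c1O | intermediate
26 | 1-[4,6-bis(benzyloxy)-2-hydroxy-3-methylphenyl]butan-1-one | CCCC(=O)c1c(O)c(C)c(OCc2ccccc2)cc1OCc1ccccc1 | intermediate
27 | 1-[4,6-bis(benzyloxy)-2-methoxy-3-methylphenyl]butan-1-one | CCCC(=O)c1c(OC)c(C)c(OCc2ccccc2)cc1OCc1ccccc1 | intermediate
28 | 1-(4,6-dihydroxy-2-methoxy-3-methylphenyl)butan-1-one | CCCC(=O)c1c(O)cc(O)c(C)c1OC | intermediate
29 | 1-{3-[(dimethylamino)methyl]-2,4-dihydroxy-6-methoxy-5-methylphenyl}butan-1-one | CCCC(=O)c1c(O)c(CN(C)C)c(O)c(C)c1OC | intermediate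
30 | CNP0171986.0, 1-[3-[(3-butanoyl-2,4-dihydroxy-6-methoxy-5-methylphenyl)methyl]-5-[(3-butanoyl-2,6-dihydroxy-4-methoxy-5-methylphenyl)methyl]-2,4,6-trihydroxyphenyl]butan-1-one | CCCC(=O)c1c(O)c(Cc2c(O)c(C)c(OC)c(C(=O)CCC)c2O)c(O)c(Cc2c(O)c(C(=O)CCC)c(O)c(C)c2OC)c1O | target

**Totals**
Total step count: 17. Longest linear sequence: 9 steps (steps 1, 2, 3, 4, 5, 9, 10, 11, 17).

**Steps most likely to fail**

Step 9 (proposed new method). The donor-substituted alkyne may add so slowly that the diene is desilylated first. The addition may stop at the open-chain Michael adduct without ring closure. The Lewis acid may strip the benzyl group from the ynol ether and open a ketene pathway. Aromatisation may proceed by loss of silanol instead of methanol, which would leave the wrong oxygen methylated. The fallback uses only known acylphloroglucinol chemistry and sets out from compound 25. Selective methylation of the most acidic, non-chelated 4-OH (Me2SO4, 1 equiv, K2CO3, acetone, rt) should give 1-(2,6-dihydroxy-4-methoxy-3-methylphenyl)butan-1-one F1, which already has the substitution pattern of ring B. Aminomethylation at its only free position (aq. CH2O, aq. Me2NH, EtOH) should give 1-{3-[(dimethylamino)methyl]-2,6-dihydroxy-4-methoxy-5-methylphenyl}butan-1-one F2. Heating F2 in dioxane at 90 °C with an excess of purchased 1-(2,4,6-trihydroxyphenyl)butan-1-one F3 should monoalkylate one of its two equivalent free positions through the quinone methide. This comes back to the route at compound 23 and leaves out steps 1 to 11.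

Step 17. The quinone methide may condense with itself, O-alkylation may compete, and the methylene bridge already present in 23 may be exchanged by reversible retro-Friedel–Crafts cleavage under the hot, amine-containing conditions. The fallback reverses the roles of the partners and sets out from compound 23. Aminomethylation at the single free carbon of its central ring (aq. CH2O, aq. Me2NH, EtOH, rt) should give 1-[3-[(3-butanoyl-2,4-dihydroxy-6-methoxy-5-methylphenyl)methyl]-5-[(dimethylamino)methyl]-2,4,6-trihydroxyphenyl]butan-1-one F4. F4 is then heated in dioxane with a large excess of the cheap monomer 28, so that the quinone methide formed on the valuable fragment is trapped at once. This comes back to the route at compound 30.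

Step 3. The benzylic cation may lose a proton to the styryl ketone faster than it takes up hydride, it may be captured by the ester carbonyl to a lactone, the aldol may revert under acid, and trifluoroacetic acid may begin to cleave benzyl ethers. The fallback replaces hydride capture by elimination and hydrogenation and sets out from compound 6. Dehydration with pyridinium p-toluenesulfonate in toluene at 60 °C should give methyl (4E)-2-methyl-3-oxo-5-[2,4,6-tris(benzyloxy)phenyl]pent-4-enoate F5. Homogeneous hydrogenation of its C=C bond with RhCl(PPh3)3 and H2 in benzene–EtOH leaves the benzyl ethers intact and comes back to the route at compound 7.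

**Further compounds**
F1 | step 9 | 1-(2,6-dihydroxy-4-methoxy-3-methylphenyl)butan-1-one | CCCC(=O)c1c(O)cc(OC)c(C)c1O
F2 | step 9 | 1-{3-[(dimethylamino)methyl]-2,6-dihydroxy-4-methoxy-5-methylphenyl}butan-1-one | CCCC(=O)c1c(O)c(CN(C)C)c(OC)c(C)c1O
F3 | step 9 | 1-(2,4,6-trihydroxyphenyl)butan-1-one (purchased) | CCCC(=O)c1c(O)cc(O)cc1O
F4 | step 17 | 1-[3-[(3-butanoyl-2,4-dihydroxy-6-methoxy-5-methylphenyl)methyl]-5-[(dimethylamino)methyl]-2,4,6-trihydroxyphenyl]butan-1-one | CCCC(=O)c1c(O)c(Cc2c(O)c(C(=O)CCC)c(O)c(C)c2OC)c(O)c(CN(C)C)c1O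
F5 | step 3 | methyl (4E)-2-methyl-3-oxo-5-[2,4,6-tris(benzyloxy)phenyl]pent-4-enoate | COC(=O)C(C)C(=O)/C=C/c1c(OCc2ccccc2)cc(OCc2ccccc2)cc1OCc1ccccc1
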